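**Plan**
Coumarin A is the one on the ethenyl bridge (atoms O1, C2, C3, C4; bridge carbons C1' next to C3 and C2' next to the ring). Coumarin B sits on the ring CH. The cyclohexene is numbered C1 (quaternary), C2 (CH), C3=C4(Me), C5, C6.
Cuts: (a) both phenols are masked as MOM ethers. (b) C3–C1' is cut together with C3=C4 of pyranone A, giving alkyne 13 and 2-formylaryl diazoacetate 16. (c) The Diels–Alder bonds C1–C2 and C5–C6 lead to 3-dienylcoumarin 10 and methacrolein. (d) O1–C2 and C3=C4 of pyranone B lead to aldehyde 3 and a C7 dienoic acid.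
Enabling feature: C3 of coumarin A is both the α-carbon of the aryl ester O1–C2(=O) and the partner of C4, a former formyl carbon ortho to O1. It can therefore enter as a diazo carbon that first takes the alkenyl group from boron and then, as a boron enolate, closes the pyranone on C4. C2' hangs on the quaternary C1, so the new alkene cannot migrate.
Forward order: benzene block 3 (used twice), then pyranone B, the cyclohexene, the alkyne, pyranone A closed during the fragment union, and deprotection.
Stereochemistry: both stereocentres come from one catalyst-controlled, formyl-endo Diels–Alder reaction. The E-alkene comes from syn-hydroboration followed by a stereoretentive 1,2-shift.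

Key step: step 8

Assumption: the sense of induction of the (S)-catalyst in step 5 is taken from the formyl C–H···O binding model for 2-substituted acroleins (addition to the Re face of C2 of methacrolein); if it proved opposite, the (R)-catalyst would be used.
Assumption: 14 is treated as a purchasable reagent; it is otherwise made from glyoxylic acid, tosylhydrazide and thionyl chloride.

Step 1
Reactants: 1 2-methoxyresorcinol
Product: 2 2,4-dihydroxy-3-methoxybenzaldehyde
Conditions: POCl3, DMF, MeCN, 0 °C → rt; then H2O, 50 °C
Reagents that add atoms: N,N-dimethylformamide CN(C)C=O (formyl carbon); water O (formyl oxygen)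
Why: Vilsmeier–Haack formylation, in which the two equivalent positions ortho to one hydroxyl and para to the other are the most nucleophilic, so a single aldehyde should form.

Step 2
Reactants: 2 2,4-dihydroxy-3-methoxybenzaldehyde
Product: 3 2-hydroxy-3-methoxy-4-(methoxymethoxy)benzaldehyde
Conditions: MOMCl (1.05 equiv), iPr2NEt, CH2Cl2, 0 °C
Reagents that add atoms: chloromethyl methyl ether COCCl
Why: Selective O-alkylation, because the 2-OH is tied up in a hydrogen bond to the formyl oxygen and the free, more acidic 4-OH should react first.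

Step 3
Reactants: 4 3-methylbut-2-enal; 5 malonic acid
Product: 6 (2E)-5-methylhexa-2,4-dienoic acid
Conditions: pyridine, piperidine (cat.), 90 °C
Reagents that add atoms: none
Why: Doebner–Knoevenagel condensation with decarboxylation, the standard route from an enal to the (2E)-dienoic acid.

Step 4
Reactants: 6 (2E)-5-methylhexa-2,4-dienoic acid; 3 2-hydroxy-3-methoxy-4-(methoxymethoxy)benzaldehyde
Product: 10 8-methoxy-7-(methoxymethoxy)-3-[(1E)-3-methylbuta-1,3-dien-1-yl]-2H-chromen-2-one, via dienoyl chloride 7 (not isolated), via dienylketene 8 (not isolated), via aryl hexa-3,5-dienoate 9 (not isolated)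
Conditions: (COCl)2, DMF (cat.), CH2Cl2, 0 °C → rt, concentrate; then 3, Et3N, CH2Cl2, 0 °C → rt; then DBU (cat.), rt; 10 kept cold and dilute and used at once
Reagents that add atoms: none
Why: Deconjugative acylation through the dienylketene (1,6-dehydrochlorination, as known for sorbyl and crotonyl chlorides with tertiary amines) places an acidic CH2 between ester and diene, and the intramolecular Knoevenagel-type aldol condensation with the ortho formyl group, the known access to 3-vinylcoumarins, should close pyranone B and leave the E-diene.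

Step 5
Reactants: 10 8-methoxy-7-(methoxymethoxy)-3-[(1E)-3-methylbuta-1,3-dien-1-yl]-2H-chromen-2-one; 11 methacrolein
Product: 12 (1S,2R)-2-[8-methoxy-7-(methoxymethoxy)-2-oxo-2H-chromen-3-yl]-1,4-dimethylcyclohex-3-ene-1-carbaldehyde (formyl cis to coumarinyl)
Conditions: 11 (excess), (S)-3,3-diphenyl-1-(o-tolyl)pyrrolo-oxazaborolidine from (S)-α,α-diphenylprolinol·Tf2NH (20 mol %), CH2Cl2, −78 → −40 °C
Reagents that add atoms: none
Why: Enantioselective Diels–Alder reaction under chiral oxazaborolidinium catalysis, in which the 1-coumarinyl ("ortho") and 3-methyl ("para") groups of the diene both direct its CH2 terminus to the CH2 of methacrolein, a phenyl group of the catalyst shields the Si face of C2 of the bound s-trans enal so that Re-face addition sets the quaternary centre as S, and the formyl-endo approach puts CHO cis to the coumarinyl group and sets C2 as R.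

Step 6
Reactants: 12 (1S,2R)-2-[8-methoxy-7-(methoxymethoxy)-2-oxo-2H-chromen-3-yl]-1,4-dimethylcyclohex-3-ene-1-carbaldehyde
Product: 13 3-[(1R,6S)-6-ethynyl-3,6-dimethylcyclohex-2-en-1-yl]-8-methoxy-7-(methoxymethoxy)-2H-chromen-2-one
Conditions: Ohira–Bestmann reagent, K2CO3, MeOH, 0 °C → rt
Reagents that add atoms: dimethyl (1-diazo-2-oxopropyl)phosphonate CC(=O)C(=[N+]=[N-])P(=O)(OC)OC
Why: Seyferth–Gilbert homologation (Ohira–Bestmann variant) of a non-enolisable aldehyde through the alkylidene carbene and a 1,2-H shift, which touches neither stereocentre and which MOM ethers and the 3-alkylcoumarin should tolerate.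

Step 7
Reactants: 3 2-hydroxy-3-methoxy-4-(methoxymethoxy)benzaldehyde; 14 glyoxylic acid chloride p-toluenesulfonylhydrazone
Product: 16 2-formyl-6-methoxy-5-(methoxymethoxy)phenyl diazoacetate, via aryl glyoxylate tosylhydrazone 15 (not isolated)
Conditions: 14, CH2Cl2, 0 °C; then Et3N (2.2 equiv), 0 °C, short contact, neutral work-up
Reagents that add atoms: none
Why: O-acylation followed by Bamford–Stevens-type loss of sulfinate is the established diazoacetate synthesis, and Et3N is too weak a base to deprotonate the diazoacetate, so the electron-rich ortho formyl group should stay untouched.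

Step 8
Reactants: 13 3-[(1R,6S)-6-ethynyl-3,6-dimethylcyclohex-2-en-1-yl]-8-methoxy-7-(methoxymethoxy)-2H-chromen-2-one; 16 2-formyl-6-methoxy-5-(methoxymethoxy)phenyl diazoacetate
Product: 20 bis(methoxymethyl) ether of the target, via alkenyl(dicyclohexyl)borane 17 (not isolated), via dienol borinate 18 (not isolated), via boron aldolate 19 (not isolated)
Conditions: Cy2BH (1.0 equiv), THF, 0 °C → rt; then slow addition of 16, −78 °C → rt (N2 evolution); then DBU (cat.), rt
Reagents that add atoms: none
Why: Proposed new method: Cy2BH adds syn to the terminal alkyne of 13 (boron on the outer carbon; the trisubstituted ring alkene, the lactone and the MOM acetals do not react with this hindered borane) to give 17, the nucleophilic diazo carbon of 16 then binds to boron, and the alkenyl group shifts 1,2 from boron to that carbon as N2 leaves, with retention of the E geometry, which makes the C3–C1' bond and, after boron moves to oxygen, the dienol borinate 18. The closest known reaction types are the Hooz reaction of organoboranes with diazoacetates (alkenyl transfer is known from alkenyldihaloboranes and alkenylboroxines), the aldol trapping of Hooz enol borinates by aldehydes, and the base-induced closure of 2-formylaryl but-3-enoates to 3-vinylcoumarins (as in step 4); new is their merger in a 2-formylaryl diazoacetate, whose diazo carbon takes up a nucleophile and an electrophile in turn. Pyranone A closes by a 6-(enolendo)-exo-trig aldol addition of C3 to the boron-activated formyl carbon C4 to give 19, and E1cB loss of Cy2BOH, completed by DBU, makes C3=C4 and the aromatic coumarin. No new stereocentre remains, since C3 and C4 of 19 become sp2, the alkene geometry is controlled by the syn hydroboration and the stereoretentive shift, and the two ring stereocentres carry no acidic hydrogen and lie away from the reacting atoms. Three selectivities are needed: attack of the diazo carbon on boron rather than on its own formyl group, which the absence of base, the low temperature, the weak Lewis acidity of a triorganoborane and the para-alkoxy deactivation of the aldehyde should secure; migration of the alkenyl rather than a cyclohexyl group, which the π-assisted shift of an sp2 carbon against a hindered secondary alkyl should secure; and α- rather than γ-attack of the dienolate, which a six- against an eight-membered ring and the neopentyl γ-carbon C2' secure. Should 18 be protonated before it cyclises, the resulting 2-formylaryl but-3-enoate would still close to 20 under the DBU treatment.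

Step 9
Reactants: 20 bis(methoxymethyl) ether of the target
Product: 21 7-hydroxy-3-[(E)-2-[(1R,2R)-2-(7-hydroxy-8-methoxy-2-oxo-2H-chromen-3-yl)-1,4-dimethylcyclohex-3-en-1-yl]ethenyl]-8-methoxy-2H-chromen-2-one (target)
Conditions: conc. HCl (cat.), MeOH–THF, 40 °C
Reagents that add atoms: none
Why: Acid-catalysed transacetalisation of both aryl MOM ethers to dimethoxymethane, mild enough that the alkenes, lactones, aryl methyl ethers and both stereocentres should be left alone.

**Compound list**
1 | 2-methoxyresorcinol (2-methoxybenzene-1,3-diol) | COc1c(O)cccc1O | starting material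
2 | 2,4-dihydroxy-3-methoxybenzaldehyde | COc1c(O)ccc(C=O)c1O | intermediate
3 | 2-hydroxy-3-methoxy-4-(methoxymethoxy)benzaldehyde | COCOc1ccc(C=O)c(O)c1OC | intermediate
4 | 3-methylbut-2-enal | CC(C)=CC=O | starting material
5 | malonic acid | OC(=O)CC(=O)O | starting material
6 | (2E)-5-methylhexa-2,4-dienoic acid | CC(C)=C/C=C/C(=O)O | intermediate
7 | (2E)-5-methylhexa-2,4-dienoyl chloride | CC(C)=C/C=C/C(=O)Cl | intermediate
8 | (3E)-5-methylhexa-1,3,5-trien-1-one (dienylketene) | C=C(C)/C=C/C=C=O | intermediate
9 | 2-formyl-6-methoxy-5-(methoxymethoxy)phenyl (3E)-5-methylhexa-3,5-dienoate | C=C(C)/C=C/CC(=O)Oc1c(C=O)ccc(OCOC)c1OC | intermediate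
10 | 8-methoxy-7-(methoxymethoxy)-3-[(1E)-3-methylbuta-1,3-dien-1-yl]-2H-chromen-2-one | C=C(C)/C=C/c1cc2ccc(OCOC)c(OC)c2oc1=O | intermediate
11 | methacrolein | C=C(C)C=O | starting material
12 | (1S,2R)-2-[8-methoxy-7-(methoxymethoxy)-2-oxo-2H-chromen-3-yl]-1,4-dimethylcyclohex-3-ene-1-carbaldehyde | O=C[C@@]1(C)CCC(C)=C[C@H]1c1cc2ccc(OCOC)c(OC)c2oc1=O | intermediate
13 | 3-[(1R,6S)-6-ethynyl-3,6-dimethylcyclohex-2-en-1-yl]-8-methoxy-7-(methoxymethoxy)-2H-chromen-2-one | C#C[C@@]1(C)CCC(C)=C[C@H]1c1cc2ccc(OCOC)c(OC)c2oc1=O | intermediate
14 | glyoxylic acid chloride p-toluenesulfonylhydrazone | Cc1ccc(cc1)S(=O)(=O)NN=CC(=O)Cl | starting material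
15 | 2-formyl-6-methoxy-5-(methoxymethoxy)phenyl glyoxylate p-toluenesulfonylhydrazone | Cc1ccc(cc1)S(=O)(=O)NN=CC(=O)Oc1c(C=O)ccc(OCOC)c1OC | intermediate
16 | 2-formyl-6-methoxy-5-(methoxymethoxy)phenyl diazoacetate | [N-]=[N+]=CC(=O)Oc1c(C=O)ccc(OCOC)c1OC | intermediate
17 | dicyclohexyl[(E)-2-(ring C1)ethenyl]borane from 13 | B(C1CCCCC1)(C1CCCCC1)/C=C/[C@@]1(C)CCC(C)=C[C@H]1c1cc2ccc(OCOC)c(OC)c2oc1=O | intermediate
18 | O-dicyclohexylboryl dienolate of the 2-formylaryl (E)-but-3-enoate (enolate geometry open) | O=Cc1ccc(OCOC)c(OC)c1OC(OB(C1CCCCC1)C1CCCCC1)=C/C=C/[C@@]1(C)CCC(C)=C[C@H]1c1cc2ccc(OCOC)c(OC)c2oc1=O | intermediate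
19 | 3-alkenyl-4-(dicyclohexylboryloxy)-3,4-dihydrocoumarin (the two transient centres C3 and C4 open) | COCOc1ccc2c(c1OC)OC(=O)C(/C=C/[C@@]1(C)CCC(C)=C[C@H]1c1cc3ccc(OCOC)c(OC)c3oc1=O)C2OB(C1CCCCC1)C1CCCCC1 | intermediate
20 | bis(methoxymethyl) ether of the target, (1R,2R), E | COc1c(OCOC)ccc2cc(/C=C/[C@@]3(C)CCC(C)=C[C@H]3c3cc4ccc(OCOC)c(OC)c4oc3=O)c(=O)oc12 | intermediate
21 | CNP0264408.1, (1R,2R), E | COc1c(O)ccc2cc(/C=C/[C@@]3(C)CCC(C)=C[C@H]3c3cc4ccc(O)c(OC)c4oc3=O)c(=O)oc12 | target

**Step count**
There are 9 steps in total. The longest linear sequence has 7 steps (1, 2, 4, 5, 6, 8, 9).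

**Steps most likely to fail**

Step 8.
- Risk: the diazo carbon may add to its own formyl group once boron or a trace of base activates it. A cyclohexyl group may migrate in place of the alkenyl group. The hindered borane may be slow to take up the diazo ester.
- Fallback (known chemistry): it sets out from 3 and 13 and returns at 20.
- 3 is heated with ethyl (triphenylphosphoranylidene)acetate in N,N-diethylaniline (Wittig olefination, isomerisation, lactonisation) to give 8-methoxy-7-(methoxymethoxy)-2H-chromen-2-one F1.
- Addition of bromine in CH2Cl2 and dehydrobromination with Et3N give 3-bromo-8-methoxy-7-(methoxymethoxy)-2H-chromen-2-one F2.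
- 13 is hydroborated as before to 17. This is coupled in the same flask with F2 under Suzuki–Miyaura conditions [Pd(PPh3)4, aq K3PO4, THF, 50 °C] to give 20 through the same C3–C1' bond.
- This detour makes 14–16 unnecessary.

Step 5.
- Risk: turnover may be slow because the lactone carbonyl and the MOM oxygens compete for the catalyst. Facial selectivity may be poor, or the formyl-endo preference weak.
- Fallback: it sets out from 10 and 11 and returns at 12.
- The cycloaddition is run without a chiral catalyst (large excess of methacrolein, toluene, BHT, 80 °C). It should give the formyl-endo adduct as the racemate, that is 12 together with its mirror image ent-12 F3.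
- Condensation with (1R,2R)-N,N'-dimethyl-1,2-diphenylethane-1,2-diamine (molecular sieves, Et2O) gives two diastereomeric imidazolidines, the aminal of 12 F4 and the aminal of ent-12 F5. These are separated by chromatography or crystallisation.
- Two-phase hydrolysis of F4 with dilute aqueous acid returns 12.

Step 4.
- Risk: O-acylation may occur without deconjugation, leaving an ester too weakly acidic to close. The diene may also dimerise by Diels–Alder reaction during the base treatment.
- Fallback: it sets out from 3 and returns at 10.
- 3 is taken to the coumarin F1 and the 3-bromocoumarin F2 as described above.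
- Mizoroki–Heck reaction of F2 with 2-methylbut-3-en-2-ol [Pd(OAc)2, P(o-tol)3, Et3N, DMF, 90 °C] gives 3-[(1E)-3-hydroxy-3-methylbut-1-en-1-yl]-8-methoxy-7-(methoxymethoxy)-2H-chromen-2-one F6.
- Mesylation and elimination (MsCl, Et3N, CH2Cl2, 0 °C → rt) give 10.

**Further compounds**
F1 | step 8 | 8-methoxy-7-(methoxymethoxy)-2H-chromen-2-one | COCOc1ccc2ccc(=O)oc2c1OC
F2 | step 8 | 3-bromo-8-methoxy-7-(methoxymethoxy)-2H-chromen-2-one | COCOc1ccc2cc(Br)c(=O)oc2c1OC
F3 | step 5 | ent-12, (1R,2S)-2-[8-methoxy-7-(methoxymethoxy)-2-oxo-2H-chromen-3-yl]-1,4-dimethylcyclohex-3-ene-1-carbaldehyde | O=C[C@]1(C)CCC(C)=C[C@@H]1c1cc2ccc(OCOC)c(OC)c2oc1=O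
F4 | step 5 | aminal of 12, (4R,5R)-1,3-dimethyl-4,5-diphenylimidazolidin-2-yl in place of CHO | c1ccccc1[C@@H]2[C@@H](c1ccccc1)N(C)C(N2C)[C@@]1(C)CCC(C)=C[C@H]1c1cc2ccc(OCOC)c(OC)c2oc1=O
F5 | step 5 | aminal of ent-12, (4R,5R)-1,3-dimethyl-4,5-diphenylimidazolidin-2-yl in place of CHO | c1ccccc1[C@@H]2[C@@H](c1ccccc1)N(C)C(N2C)[C@]1(C)CCC(C)=C[C@@H]1c1cc2ccc(OCOC)c(OC)c2oc1=O
F6 | step 4 | 3-[(1E)-3-hydroxy-3-methylbut-1-en-1-yl]-8-methoxy-7-(methoxymethoxy)-2H-chromen-2-one | CC(C)(O)/C=C/c1cc2ccc(OCOC)c(OC)c2oc1=O
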